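**Retrosynthetic overview**
1. The target (17) ⇒ the Z-ene-1,4-dione is unveiled last by singlet-oxygen opening of the 2,5-bridged furan in acetate 16 (furan = masked C3–C6 enedione).
2. The 13-membered ring, the C1–C2 bond and the C1/C2 stereodiad ⇒ a new Ru–H, redox-neutral macrocyclising diene hydrohydroxyalkylation of the open-chain furfuryl alcohol/1,3-diene 14.
3. Butenolide and diene side chain ⇒ Ru-catalysed alkene–alkyne (Alder-ene) coupling of γ-hydroxy-ynoate 11 with 2-methylpenta-1,4-diene; C10 comes from Zn-ProPhenol propiolate addition to aldehyde 9.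
4. trans-Cyclopropane (C7, quaternary C8) ⇒ Charette asymmetric cyclopropanation of (E)-furyl allylic alcohol 7 ⇐ Stille coupling of furylstannane 4 with vinyl iodide 6.
5. Ring order: furan (purchased) → cyclopropane → butenolide → 13-membered carbocycle → furan opened to the enedione.

Assumption: positions are labelled cembranoid-style (C1 = CH–isopropenyl, C2 = CH–OAc, C3–C6 = dione/furan carbons, C7/C8/C9 = cyclopropane, C10 = lactone CH–O, C11=C12 = butenolide alkene, C13–C14 = CH2CH2). The target is then (1S,2S,7S,8S,10S,4Z). Compounds 1, 5, 10 and 12 are taken as catalogue chemicals.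

**Step 1**
Reactants: 1 (3-methylfuran-2-carbaldehyde)
Product: 2 ((3-methylfuran-2-yl)methanol)
Conditions: NaBH4, MeOH, 0 °C
Reagents that add atoms: none (hydride only)
Why: Simple borohydride reduction parks the future C2 aldehyde at the alcohol level, the oxidation level required by the key step.

**Step 2**
Reactants: 2 ((3-methylfuran-2-yl)methanol)
Product: 3 (triisopropyl[(3-methylfuran-2-yl)methoxy]silane)
Conditions: TIPSCl, imidazole, DMF, rt
Reagents that add atoms: triisopropylsilyl chloride, CC(C)[Si](Cl)(C(C)C)C(C)C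
Why: Standard O-silylation; the TIPS ether tolerates n-BuLi, zinc carbenoids, Me2Zn and cationic Ru.

**Step 3**
Reactants: 3 (TIPS ether)
Product: 4 (tributyl(4-methyl-5-{[(triisopropylsilyl)oxy]methyl}furan-2-yl)stannane)
Conditions: n-BuLi, THF, −78 → 0 °C; then Bu3SnCl, −78 °C → rt
Reagents that add atoms: tributyltin chloride, CCCC[Sn](Cl)(CCCC)CCCC
Why: Directed α-lithiation occurs at the only free furan α-position (C5) and is trapped as the stannane.

**Step 4**
Reactants: 5 (prop-2-yn-1-ol)
Product: 6 ((2E)-3-iodo-2-methylprop-2-en-1-ol)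
Conditions: Me3Al (3 equiv), Cp2ZrCl2 (25 mol %), CH2Cl2, 0 °C → rt; then I2, THF, −30 °C
Reagents that add atoms: trimethylaluminium, C[Al](C)C; iodine, II
Why: Negishi Zr-catalysed syn-carboalumination followed by iodinolysis with retention gives the E-trisubstituted vinyl iodide, the geometry that later becomes the trans-cyclopropane.

**Step 5**
Reactants: 4 (furylstannane) + 6 (vinyl iodide)
Product: 7 ((2E)-2-methyl-3-(4-methyl-5-{[(triisopropylsilyl)oxy]methyl}furan-2-yl)prop-2-en-1-ol)
Conditions: Pd(PPh3)4 (5 mol %), CuI, CsF, DMF, rt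
Reagents that add atoms: none (all atoms from 4 and 6)
Why: Stille coupling proceeds with retention of alkene geometry and tolerates the free allylic alcohol.

**Step 6**
Reactants: 7 ((E)-allylic alcohol)
Product: 8 ([(1S,2S)-1-methyl-2-(4-methyl-5-{[(triisopropylsilyl)oxy]methyl}furan-2-yl)cyclopropyl]methanol)
Conditions: Zn(CH2I)2·DME (from Et2Zn, CH2I2, DME), (4R,5R)-2-butyl-N,N,N′,N′-tetramethyl-1,3,2-dioxaborolane-4,5-dicarboxamide (1.2 equiv), CH2Cl2, −10 °C → rt
Reagents that add atoms: diiodomethane, ICI (delivers CH2)
Why: Charette asymmetric Simmons–Smith cyclopropanation; stereospecific syn CH2 transfer to the E-alkene fixes furyl trans to CH2OH (cis to CH3), and the (R,R)-boronate-bound zinc alkoxide directs the carbenoid to the face giving (1S,2S) (same sense as cinnamyl alcohol → (1S,2S)-2-phenylcyclopropylmethanol), setting C7 and quaternary C8.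

**Step 7**
Reactants: 8 (cyclopropylmethanol)
Product: 9 ((1S,2S)-1-methyl-2-(4-methyl-5-{[(triisopropylsilyl)oxy]methyl}furan-2-yl)cyclopropane-1-carbaldehyde)
Conditions: Dess–Martin periodinane, NaHCO3, CH2Cl2, 0 °C → rt
Reagents that add atoms: none
Why: Buffered Dess–Martin oxidation; the α-carbon is quaternary, so the aldehyde cannot epimerise.

**Step 8**
Reactants: 9 (cyclopropyl aldehyde) + 10 (methyl propiolate)
Product: 11 (methyl (4R)-4-hydroxy-4-[(1S,2S)-1-methyl-2-(4-methyl-5-{[(triisopropylsilyl)oxy]methyl}furan-2-yl)cyclopropyl]but-2-ynoate)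
Conditions: (S,S)-ProPhenol (20 mol %), Me2Zn (3 equiv), Ph3P=O (40 mol %), toluene, 4 °C
Reagents that add atoms: none (all atoms from 9 and 10)
Why: Dinuclear Zn-ProPhenol asymmetric alkynylation delivers the zinc propiolate under catalyst control to the Si face of the non-enolisable aldehyde, setting C10 as 4R (this becomes 10S once C11 is sp2); the ligand antipode is assigned by analogy with simple aldehydes and must be confirmed, and both enantiomers are commercial.

**Step 9**
Reactants: 11 (γ-hydroxy-ynoate) + 12 (2-methylpenta-1,4-diene)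
Product: 13 ((5S)-3-[(2E)-4-methylpenta-2,4-dien-1-yl]-5-[(1S,2S)-1-methyl-2-(4-methyl-5-{[(triisopropylsilyl)oxy]methyl}furan-2-yl)cyclopropyl]furan-2(5H)-one)
Conditions: [CpRu(MeCN)3]PF6 (10 mol %), 12 (4 equiv), acetone, rt; PPTS (cat.) to complete lactonisation (−MeOH)
Reagents that add atoms: none (all atoms from 11 and 12)
Why: Ru-catalysed alkene–alkyne (Alder-ene) coupling joins the monosubstituted alkene terminus of 12 to the ynoate α-carbon with syn H/C addition, so the ester sits cis to the carbinol and lactonises to the butenolide; β-H elimination of the bis-allylic hydrogen gives the conjugated diene, and C10 is untouched.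

**Step 10**
Reactants: 13 (silyl ether)
Product: 14 ((5S)-5-{(1S,2S)-2-[5-(hydroxymethyl)-4-methylfuran-2-yl]-1-methylcyclopropyl}-3-[(2E)-4-methylpenta-2,4-dien-1-yl]furan-2(5H)-one)
Conditions: TBAF, AcOH (1:1), THF, 0 °C → rt
Reagents that add atoms: none
Why: Fluoride desilylation, buffered with AcOH so the base-sensitive butenolide γ-H (C10) is not epimerised.

**Step 11 (key step, new)**
Reactants: 14 (open-chain furfuryl alcohol / 1,3-diene)
Product: 15 (macrocyclic furfuryl alcohol, (1S,2S,7S,8S,10S): 13-membered carbocycle bridged 2,5 by the 3-methylfuran; isopropenyl on C1, OH on C2, trans-cyclopropane C7/C8 linking furan to the butenolide γ-carbon C10, butenolide α-carbon tied to C1 by CH2CH2)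
Conditions: RuH2(CO)(PPh3)3 (10 mol %), enantiopure DM-SEGPHOS (10 mol %, of the sense that gives 15), 2,4,6-(i-Pr)3C6H2SO3H (10 mol %), THF, 95 °C (sealed), syringe-pump addition of 14, final 3 mM
Reagents that add atoms: none (14 and 15 are isomers, C20H24O4)
Why: Proposed new method: a macrocyclising, redox-neutral Ru-catalysed diene hydrohydroxyalkylation. The Ru(II) sulfonate dehydrogenates the furfuryl alcohol to the 2-formylfuran, and the resulting Ru–H adds to the diene at C14 (same regiochemical sense as isoprene; the alkene geometry is erased) to give a 1-alkyl-2-methylallyl-ruthenium. Its primary (E)-σ-allyl form adds through a closed chair transition state to the tethered aldehyde with allylic transposition, forming C1–C2, the isopropenyl group, the 13-membered ring and the anti (1S,2S) diad, with the aldehyde face selected by the chiral bisphosphine (enantiomer to be chosen by screening) and the furanophane conformation. The closest known reaction types are the intermolecular Ru-catalysed transfer-hydrogenative coupling of butadiene/isoprene with benzylic alcohols (carbonyl crotylation from the alcohol oxidation level) and the CrCl2 Nozaki–Hiyama–Kishi macrocyclisation of furfural/allyl bromide precursors to furanobutenolide cembranoids.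

**Step 12**
Reactants: 15 (macrocyclic alcohol)
Product: 16 (C2 acetate of 15, (1S,2S,7S,8S,10S))
Conditions: Ac2O, pyridine, DMAP (cat.), CH2Cl2, 0 °C → rt
Reagents that add atoms: acetic anhydride, CC(=O)OC(C)=O
Why: Standard acylation installs the natural acetate and blocks the Achmatowicz pathway a free furfuryl alcohol would follow in the next step.

**Step 13**
Reactants: 16 (furan acetate)
Product: 17 (target)
Conditions: O2, methylene blue (cat.), visible light, CH2Cl2, −78 °C; then Me2S, −78 °C → rt
Reagents that add atoms: dioxygen, O=O (one O retained; the other leaves as DMSO)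
Why: Singlet-oxygen [4+2] addition to the trisubstituted furan (far faster than ene reaction of the isopropenyl group or attack on the butenolide) gives the 2,5-endoperoxide, and Me2S reduction opens it to the cis-2-ene-1,4-dione; the Z geometry is dictated by the furan ring and no stereocentre is touched.

**Compound list**
1 | 3-methylfuran-2-carbaldehyde | Cc1ccoc1C=O | starting material
2 | (3-methylfuran-2-yl)methanol | Cc1ccoc1CO | intermediate
3 | triisopropyl[(3-methylfuran-2-yl)methoxy]silane | Cc1ccoc1CO[Si](C(C)C)(C(C)C)C(C)C | intermediate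
4 | tributyl(4-methyl-5-{[(triisopropylsilyl)oxy]methyl}furan-2-yl)stannane | Cc1cc([Sn](CCCC)(CCCC)CCCC)oc1CO[Si](C(C)C)(C(C)C)C(C)C | intermediate
5 | prop-2-yn-1-ol | C#CCO | starting material
6 | (2E)-3-iodo-2-methylprop-2-en-1-ol | OC/C(C)=C/I | intermediate
7 | (2E)-2-methyl-3-(4-methyl-5-{[(triisopropylsilyl)oxy]methyl}furan-2-yl)prop-2-en-1-ol | OC/C(C)=C/c1cc(C)c(CO[Si](C(C)C)(C(C)C)C(C)C)o1 | intermediate
8 | [(1S,2S)-1-methyl-2-(4-methyl-5-{[(triisopropylsilyl)oxy]methyl}furan-2-yl)cyclopropyl]methanol | OC[C@@]1(C)C[C@@H]1c2cc(C)c(CO[Si](C(C)C)(C(C)C)C(C)C)o2 | intermediate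
9 | (1S,2S)-1-methyl-2-(4-methyl-5-{[(triisopropylsilyl)oxy]methyl}furan-2-yl)cyclopropane-1-carbaldehyde | O=C[C@@]1(C)C[C@@H]1c2cc(C)c(CO[Si](C(C)C)(C(C)C)C(C)C)o2 | intermediate
10 | methyl propiolate | C#CC(=O)OC | starting material
11 | methyl (4R)-4-hydroxy-4-[(1S,2S)-1-methyl-2-(4-methyl-5-{[(triisopropylsilyl)oxy]methyl}furan-2-yl)cyclopropyl]but-2-ynoate | COC(=O)C#C[C@H](O)[C@@]1(C)C[C@@H]1c2cc(C)c(CO[Si](C(C)C)(C(C)C)C(C)C)o2 | intermediate
12 | 2-methylpenta-1,4-diene | C=CCC(C)=C | starting material
13 | (5S)-3-[(2E)-4-methylpenta-2,4-dien-1-yl]-5-[(1S,2S)-1-methyl-2-(4-methyl-5-{[(triisopropylsilyl)oxy]methyl}furan-2-yl)cyclopropyl]furan-2(5H)-one | C=C(C)/C=C/CC1=C[C@H](OC1=O)[C@@]2(C)C[C@@H]2c3cc(C)c(CO[Si](C(C)C)(C(C)C)C(C)C)o3 | intermediate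
14 | (5S)-5-{(1S,2S)-2-[5-(hydroxymethyl)-4-methylfuran-2-yl]-1-methylcyclopropyl}-3-[(2E)-4-methylpenta-2,4-dien-1-yl]furan-2(5H)-one | C=C(C)/C=C/CC1=C[C@H](OC1=O)[C@@]2(C)C[C@@H]2c3cc(C)c(CO)o3 | intermediate
15 | (1S,2S,7S,8S,10S) macrocyclic furfuryl alcohol (furan-bridged 13-membered carbocycle with trans-cyclopropane and butenolide; 2-OH, 1-isopropenyl) | C=C(C)[C@@H]1CCC2=C[C@H](OC2=O)[C@@]3(C)C[C@@H]3c4cc(C)c(o4)[C@H]1O | intermediate
16 | (1S,2S,7S,8S,10S) C2 acetate of 15 | C=C(C)[C@@H]1CCC2=C[C@H](OC2=O)[C@@]3(C)C[C@@H]3c4cc(C)c(o4)[C@H]1OC(C)=O | intermediate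
17 | target, (1S,2S,7S,8S,10S,4Z) | C=C(C)[C@@H]1CCC2=C[C@H](OC2=O)[C@@]2(C)C[C@@H]2C(=O)/C=C(/C)C(=O)[C@H]1OC(C)=O | target

**Totals**
Total steps: 13. Longest linear sequence: 12 (1 → 17 via steps 1–3 and 5–13; step 4 is the one-step side branch).

**Three steps most likely to fail, with fallbacks**
1. Step 11 (new Ru macrocyclisation). Risks are hydrometalation at the wrong diene terminus, oligomerisation, Ru–H reduction or isomerisation of the butenolide/skipped diene, and wrong C1/C2 diastereomer. Fallback (known chemistry): the Nozaki–Hiyama–Kishi closure. Couple 11 with allyl alcohol under the same Ru alkene–alkyne conditions to give the 3-oxopropyl butenolide, then Wittig with Ph3P=C(Me)CHO, NaBH4, CBr4/PPh3, HF·pyridine and MnO2 to reach the allyl bromide/furfural. Stoichiometric CrCl2 in THF at high dilution then gives 15, and steps 12–13 follow.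
2. Step 9 (Alder-ene coupling with a skipped diene). Risks are sequestration of CpRu+ by the conjugated diene product and poor chemoselectivity. Fallback: use allyl alcohol as the ene partner (the established variant), Wittig with Ph3P=C(Me)CHO and NaBH4 to the (E)-allylic alcohol, convert it to its methyl carbonate, and regenerate diene 13 by Pd(0)-catalysed 1,4-elimination (π-allyl formation, then β-H loss from C14).
3. Step 8 (catalyst-controlled alkynylation of a hindered, chiral donor–acceptor cyclopropyl aldehyde). Risks are a mismatched pairing or low conversion. Fallback: add LiC≡CCO2Me non-selectively at −78 °C, oxidise to the ynone with Dess–Martin periodinane, and reduce with (R)-Me-CBS/catecholborane (tertiary cyclopropyl as the large group), so C10 is set by ketone reduction instead of C–C addition.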